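The synthesis rests on making the benzene ring (ring A) instead of substituting it: the ring carbon that carries C1 lies meta to both hydroxylated carbons, an alternating oxygen pattern that maps directly onto a 1,3,5-tricarbonyl chain. In the key step a mild base folds diketo-dioxinone 19 by intramolecular aldol condensation, forging the one missing ring C–C bond and aromatising in the same operation to the acetonide-masked resorcylate 21, whose carboxyl carbon is later expelled as CO2. Precursor 19 is an (R)-configured open chain carrying the C2 oxygen as a TBS ether and the C8 ketone as a dioxolane; its single stereocentre is set early by asymmetric hydrogenation of a β-keto ester.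

Key step: step 10

Assumption (chemistry): the chain is numbered C1 (benzylic CH2), C2 (acetoxy carbon, R by CIP: O > C1 > C3 > H), C3–C7 (methylenes), C8 (ketone), C9–C13 (pentyl). LiN(SiMe3)2, LiN(iPr)2 and iPrMgCl are used as purchased solutions. Compound 19 is drawn as its triketo tautomer although it will be largely enolised.

Step 1
Reactants: 1 1-morpholinocyclohexene; 2 hexanoyl chloride
Product: 4 2-hexanoylcyclohexan-1-one, via acylated enamine 3 (not isolated)
Conditions: Et3N, CH2Cl2, 0 °C → rt; then 6 M HCl (aq), reflux
Reagents that add atoms: water, O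
Why: Stork enamine acylation, in which the nucleophilic β-carbon of the morpholine enamine should be C-acylated by the acid chloride while Et3N takes up HCl, after which aqueous acid hydrolyses the vinylogous amide 3 to the β-diketone.

Step 2
Reactants: 4 2-hexanoylcyclohexan-1-one
Product: 5 7-oxododecanoic acid
Conditions: NaOH (aq), EtOH, reflux; then HCl (aq)
Reagents that add atoms: sodium hydroxide, [Na+].[OH-]
Why: Retro-Claisen cleavage of a β-diketone, in which hydroxide should add to the more electrophilic ring carbonyl and the ring C–C bond breaks to release the enolate of the open-chain ketone, extending the hexanoyl unit by six carbons to the 7-oxo acid.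

Step 3
Reactants: 5 7-oxododecanoic acid; 6 potassium methyl malonate (KO2CCH2CO2Me)
Product: 9 methyl 3,9-dioxotetradecanoate, via acyl imidazolide 7 (not isolated), via acylmalonate half-ester 8 (not isolated)
Conditions: CDI, THF, rt; then 6, MgCl2, Et3N, MeCN, rt → 40 °C; 1 M HCl work-up
Reagents that add atoms: none
Why: Masamune–Brooks homologation, in which the acyl imidazolide should C-acylate the magnesium enolate of the malonate half-ester and the acylmalonic acid then loses CO2 on acidic work-up, the isolated ketone being inert to these near-neutral conditions.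

Step 4
Reactants: 9 methyl 3,9-dioxotetradecanoate
Product: 10 methyl (R)-3-hydroxy-9-oxotetradecanoate
Conditions: H2 (10 atm), RuCl2[(R)-BINAP] (1 mol %), MeOH, 50 °C
Reagents that add atoms: none
Why: Noyori asymmetric hydrogenation, in which the divalent ruthenium–BINAP catalyst binds the β-keto ester as a chelate and delivers hydrogen to one ketone face, the (R)-ligand giving the (R)-carbinol as it does for simple 3-oxoalkanoates, whereas the unfunctionalised C9 ketone cannot chelate and should stay untouched.

Step 5
Reactants: 10 methyl (R)-3-hydroxy-9-oxotetradecanoate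
Product: 11 methyl (R)-3-[(tert-butyldimethylsilyl)oxy]-9-oxotetradecanoate
Conditions: TBSCl, imidazole, DMF, rt
Reagents that add atoms: tert-butyldimethylsilyl chloride, CC(C)(C)[Si](C)(C)Cl
Why: Imidazole-promoted silylation of a secondary alcohol, which leaves the stereocentre untouched and blocks retro-aldol and hemiketal pathways in the later enolate steps.

Step 6
Reactants: 11 methyl (R)-3-[(tert-butyldimethylsilyl)oxy]-9-oxotetradecanoate
Product: 12 methyl (R)-3-[(tert-butyldimethylsilyl)oxy]-8-(2-pentyl-1,3-dioxolan-2-yl)octanoate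
Conditions: (Me3SiOCH2)2, Me3SiOTf (5 mol %), CH2Cl2, −78 → −20 °C; pyridine quench
Reagents that add atoms: 1,2-bis(trimethylsilyloxy)ethane, C[Si](C)(C)OCCO[Si](C)(C)C
Why: Noyori ketalisation, in which silyl triflate catalysis transfers the bis-silylated diol to the dialkyl ketone under aprotic low-temperature conditions, driven by formation of hexamethyldisiloxane, so that the TBS ether and the methyl ester should survive.

Step 7
Reactants: 12 methyl (R)-3-[(tert-butyldimethylsilyl)oxy]-8-(2-pentyl-1,3-dioxolan-2-yl)octanoate
Product: 13 (R)-3-[(tert-butyldimethylsilyl)oxy]-N-methoxy-N-methyl-8-(2-pentyl-1,3-dioxolan-2-yl)octanamide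
Conditions: MeNHOMe·HCl, iPrMgCl, THF, −20 → 0 °C
Reagents that add atoms: N,O-dimethylhydroxylamine hydrochloride, CNOC.Cl
Why: Weinreb amide formation by aminolysis of the ester with the chloromagnesium amide generated in the flask, a transformation routinely applied to β-silyloxy esters and compatible with the ketal at low temperature.

Step 8
Reactants: 14 2,2,6-trimethyl-4H-1,3-dioxin-4-one; 15 acetyl chloride
Product: 17 2,2-dimethyl-6-(2-oxopropyl)-4H-1,3-dioxin-4-one, via lithium dienolate 16 (not isolated)
Conditions: LiN(SiMe3)2 (2 equiv per AcCl, 14 in twofold excess), THF, −78 °C; then AcCl, −78 °C; aq NH4Cl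
Reagents that add atoms: none
Why: Vinylogous Claisen-type C-acylation, in which the lithium dienolate of the dioxinone should react with the acid chloride at its γ-carbon (the exocyclic methylene), the enolate being used in excess because the more acidic product consumes one equivalent as base.

Step 9
Reactants: 17 2,2-dimethyl-6-(2-oxopropyl)-4H-1,3-dioxin-4-one; 13 (R)-3-[(tert-butyldimethylsilyl)oxy]-N-methoxy-N-methyl-8-(2-pentyl-1,3-dioxolan-2-yl)octanamide
Product: 19 (R)-6-{6-[(tert-butyldimethylsilyl)oxy]-2,4-dioxo-11-(2-pentyl-1,3-dioxolan-2-yl)undecyl}-2,2-dimethyl-4H-1,3-dioxin-4-one, via dilithium dianion 18 (not isolated)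
Conditions: LiN(iPr)2 (2 equiv per 17, 17 in excess over 13), THF, −78 → −40 °C; then 13, −78 → −20 °C; aq NH4Cl; product carried on after rapid filtration only
Reagents that add atoms: none
Why: Dianion Claisen acylation of a 1,3-dicarbonyl dianion by a Weinreb amide, in which the more basic terminal carbanion of 18 should add to the amide to give a chelated tetrahedral intermediate that releases the 1,3-diketone only on quench, so over-addition and proton exchange with the product are avoided and C2 is untouched.

Step 10
Reactants: 19 (R)-6-{6-[(tert-butyldimethylsilyl)oxy]-2,4-dioxo-11-(2-pentyl-1,3-dioxolan-2-yl)undecyl}-2,2-dimethyl-4H-1,3-dioxin-4-one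
Product: 21 (R)-5-{2-[(tert-butyldimethylsilyl)oxy]-7-(2-pentyl-1,3-dioxolan-2-yl)heptyl}-7-hydroxy-2,2-dimethyl-4H-benzo[d][1,3]dioxin-4-one, via cyclic aldol 20 (not isolated)
Conditions: Et3N (5 equiv), CH2Cl2, rt
Reagents that add atoms: none
Why: Triethylamine removes a proton from the methylene flanked by the dioxinone and the neighbouring ketone, and the extended vinylogous enolate attacks through dioxinone C5 on the distal ketone carbon (the one attached to C1) to give carbinol 20, after which β-elimination of water and enolisation of the remaining ring ketone should deliver the aromatic resorcylate irreversibly. The closest known reaction type is the amine-mediated aldol aromatisation of diketo-dioxinones to 2,2-dimethylbenzodioxinone resorcylates, a laboratory counterpart of polyketide aldol folding. The single new ring (ring A, six-membered, carbocyclic) closes in a 6-(enolexo)-exo-trig aldol between dioxinone C5 and the terminal ketone. No stereocentre is created in 21, since the two transient sp3 centres of 20 are erased on aromatisation, and C2 is not involved. The step needs C–C closure in preference to O-cyclisation to a pyranone and to E1cB loss of the C2 silyloxy group: the acetal bridge of the dioxinone ties up the ester oxygen and leaves C5 as the only nucleophile that can reach a carbonyl through a six-membered transition state, while the 1,3-diketone sits as its enol or enolate under the mild amine base so that the C1–H bonds next to the silyloxy carbon are poorly acidic and the bulky silanolate is a reluctant leaving group.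

Step 11
Reactants: 21 (R)-5-{2-[(tert-butyldimethylsilyl)oxy]-7-(2-pentyl-1,3-dioxolan-2-yl)heptyl}-7-hydroxy-2,2-dimethyl-4H-benzo[d][1,3]dioxin-4-one
Product: 24 (R)-1-(3,5-dihydroxyphenyl)-2-hydroxytridecan-8-one, via resorcylic acid 22 (not isolated), via silyl ketal resorcinol 23 (not isolated)
Conditions: 6 M NaOH (aq), MeOH, 120 °C, sealed tube; then HCl (aq) to pH 1, THF, 40 °C
Reagents that add atoms: water, O
Why: Ester saponification, decarboxylation of a β-resorcylic acid and acid hydrolysis of silyl ether and ketal in one pot, in which hot hydroxide opens the acetonide ester, the electron-rich ring is protonated at the carboxyl-bearing carbon and loses CO2 (finishing in the warm acidic stage if incomplete in base), the ketal shields C8 from aldol chemistry during the basic stage, and aqueous acid then frees the C2 alcohol and the C8 ketone without touching the configuration.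

Step 12
Reactants: 24 (R)-1-(3,5-dihydroxyphenyl)-2-hydroxytridecan-8-one
Product: 25 (R)-5-(2-acetoxy-8-oxotridecyl)-1,3-phenylene diacetate
Conditions: Ac2O, pyridine, DMAP (cat), CH2Cl2, 0 °C → rt
Reagents that add atoms: acetic anhydride, CC(=O)OC(C)=O
Why: DMAP-catalysed exhaustive acetylation of the two phenols and the secondary alcohol, a step in which neither acyl migration nor epimerisation at C2 is possible.

Step 13
Reactants: 25 (R)-5-(2-acetoxy-8-oxotridecyl)-1,3-phenylene diacetate
Product: 26 (R)-1-(3,5-dihydroxyphenyl)-8-oxotridecan-2-yl acetate (CNP0213461.1)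
Conditions: NH4OAc (excess), MeOH–H2O 4:1, rt
Reagents that add atoms: none
Why: Chemoselective solvolysis of aryl esters, in which the aryl acetates, whose phenoxide leaving groups are far better than an alkoxide, should undergo ammonium acetate-mediated methanolysis at room temperature while the secondary alkyl acetate at C2 and the C8 ketone stay intact.

Compound list
1 | 1-morpholinocyclohexene [4-(cyclohex-1-en-1-yl)morpholine] | C1CCC(=CC1)N1CCOCC1 | starting material
2 | hexanoyl chloride | CCCCCC(Cl)=O | starting material
3 | 1-(2-morpholinocyclohex-1-en-1-yl)hexan-1-one (acylated enamine; not isolated) | CCCCCC(=O)C1=C(CCCC1)N1CCOCC1 | intermediate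
4 | 2-hexanoylcyclohexan-1-one | CCCCCC(=O)C1CCCCC1=O | intermediate
5 | 7-oxododecanoic acid | CCCCCC(=O)CCCCCC(=O)O | intermediate
6 | potassium methyl malonate | COC(=O)CC(=O)[O-].[K+] | starting material
7 | 1-(1H-imidazol-1-yl)dodecane-1,7-dione (acyl imidazolide; not isolated) | CCCCCC(=O)CCCCCC(=O)n1ccnc1 | intermediate
8 | 2-(methoxycarbonyl)-3,9-dioxotetradecanoic acid (acylmalonate half-ester; not isolated) | CCCCCC(=O)CCCCCC(=O)C(C(=O)O)C(=O)OC | intermediate
9 | methyl 3,9-dioxotetradecanoate | CCCCCC(=O)CCCCCC(=O)CC(=O)OC | intermediate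
10 | methyl (R)-3-hydroxy-9-oxotetradecanoate | CCCCCC(=O)CCCCC[C@H](CC(=O)OC)O | intermediate
11 | methyl (R)-3-[(tert-butyldimethylsilyl)oxy]-9-oxotetradecanoate | CCCCCC(=O)CCCCC[C@H](CC(=O)OC)O[Si](C)(C)C(C)(C)C | intermediate
12 | methyl (R)-3-[(tert-butyldimethylsilyl)oxy]-8-(2-pentyl-1,3-dioxolan-2-yl)octanoate | CCCCCC1(OCCO1)CCCCC[C@H](CC(=O)OC)O[Si](C)(C)C(C)(C)C | intermediate
13 | (R)-3-[(tert-butyldimethylsilyl)oxy]-N-methoxy-N-methyl-8-(2-pentyl-1,3-dioxolan-2-yl)octanamide | CCCCCC1(OCCO1)CCCCC[C@H](CC(=O)N(C)OC)O[Si](C)(C)C(C)(C)C | intermediate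
14 | 2,2,6-trimethyl-4H-1,3-dioxin-4-one | CC1=CC(=O)OC(C)(C)O1 | starting material
15 | acetyl chloride | CC(Cl)=O | starting material
16 | lithium 2,2-dimethyl-6-methylidene-6H-1,3-dioxin-4-olate (lithium dienolate of 14; not isolated) | [Li+].C=C1C=C([O-])OC(C)(C)O1 | intermediate
17 | 2,2-dimethyl-6-(2-oxopropyl)-4H-1,3-dioxin-4-one | CC(=O)CC1=CC(=O)OC(C)(C)O1 | intermediate
18 | dilithium dianion of 17 (bis-enolate; not isolated) | [Li+].[Li+].C=C([O-])C=C1C=C([O-])OC(C)(C)O1 | intermediate
19 | (R)-6-{6-[(tert-butyldimethylsilyl)oxy]-2,4-dioxo-11-(2-pentyl-1,3-dioxolan-2-yl)undecyl}-2,2-dimethyl-4H-1,3-dioxin-4-one | CCCCCC1(OCCO1)CCCCC[C@H](CC(=O)CC(=O)CC2=CC(=O)OC(C)(C)O2)O[Si](C)(C)C(C)(C)C | intermediate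
20 | 5-{(R)-2-[(tert-butyldimethylsilyl)oxy]-7-(2-pentyl-1,3-dioxolan-2-yl)heptyl}-5-hydroxy-2,2-dimethyl-5,6-dihydro-4H-benzo[d][1,3]dioxine-4,7(4aH)-dione (cyclic aldol, epimers at C4a and C5; not isolated) | CCCCCC1(OCCO1)CCCCC[C@H](CC2(O)CC(=O)C=C3OC(C)(C)OC(=O)C23)O[Si](C)(C)C(C)(C)C | intermediate
21 | (R)-5-{2-[(tert-butyldimethylsilyl)oxy]-7-(2-pentyl-1,3-dioxolan-2-yl)heptyl}-7-hydroxy-2,2-dimethyl-4H-benzo[d][1,3]dioxin-4-one | CCCCCC1(OCCO1)CCCCC[C@H](Cc2cc(O)cc3OC(C)(C)OC(=O)c23)O[Si](C)(C)C(C)(C)C | intermediate
22 | (R)-2-{2-[(tert-butyldimethylsilyl)oxy]-7-(2-pentyl-1,3-dioxolan-2-yl)heptyl}-4,6-dihydroxybenzoic acid (present as its sodium salt; not isolated) | CCCCCC1(OCCO1)CCCCC[C@H](Cc2cc(O)cc(O)c2C(=O)O)O[Si](C)(C)C(C)(C)C | intermediate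
23 | (R)-5-{2-[(tert-butyldimethylsilyl)oxy]-7-(2-pentyl-1,3-dioxolan-2-yl)heptyl}benzene-1,3-diol (not isolated) | CCCCCC1(OCCO1)CCCCC[C@H](Cc2cc(O)cc(O)c2)O[Si](C)(C)C(C)(C)C | intermediate
24 | (R)-1-(3,5-dihydroxyphenyl)-2-hydroxytridecan-8-one | CCCCCC(=O)CCCCC[C@H](Cc1cc(O)cc(O)c1)O | intermediate
25 | (R)-5-(2-acetoxy-8-oxotridecyl)-1,3-phenylene diacetate | CCCCCC(=O)CCCCC[C@H](Cc1cc(OC(C)=O)cc(OC(C)=O)c1)OC(C)=O | intermediate
26 | (R)-1-(3,5-dihydroxyphenyl)-8-oxotridecan-2-yl acetate (CNP0213461.1) | CCCCCC(=O)CCCCC[C@H](Cc1cc(O)cc(O)c1)OC(C)=O | target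

Total step count: 13. Longest linear sequence: 12 steps (steps 1–7 and 9–13, from 1 and 2); step 8 is a one-step branch from 14 and 15.

Steps most likely to fail

Step 10. The enolised chain could divert into O-cyclisation to a pyranone, stall at the carbinol stage, or lose silanolate by β-elimination before the carbocycle closes. The fallback sets out from 19 and returns at 22 (inside step 11), and so at 24; it decouples ring formation from the dioxinone. Heating 19 in toluene with MeOH at about 100 °C should expel acetone by retro-[4+2] fragmentation and trap the acylketene as methyl (R)-9-[(tert-butyldimethylsilyl)oxy]-3,5,7-trioxo-14-(2-pentyl-1,3-dioxolan-2-yl)tetradecanoate F1. Treatment with Cs2CO3 in MeOH at room temperature, then acidification with AcOH, should bring about aldol condensation of the open-chain triketo ester (C2 onto the C7 ketone) and aromatisation to methyl (R)-2-{2-[(tert-butyldimethylsilyl)oxy]-7-(2-pentyl-1,3-dioxolan-2-yl)heptyl}-4,6-dihydroxybenzoate F2. F2 then takes the place of 21 in step 11, where hot NaOH saponifies it to 22.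

Step 9. Acylation of the soft, hindered dianion by the amide may be slow at low temperature, so that deprotonation of the amide next to its carbonyl and β-elimination of the silyloxy group compete. The fallback sets out from 13 and returns at 19; it replaces the acylation by an aldol addition followed by oxidation. Reduction of 13 with iBu2AlH in CH2Cl2 at −78 °C should give (R)-3-[(tert-butyldimethylsilyl)oxy]-8-(2-pentyl-1,3-dioxolan-2-yl)octanal F3. Addition of this far more electrophilic aldehyde to dianion 18 at −78 °C should give 6-{(6R)-6-[(tert-butyldimethylsilyl)oxy]-4-hydroxy-2-oxo-11-(2-pentyl-1,3-dioxolan-2-yl)undecyl}-2,2-dimethyl-4H-1,3-dioxin-4-one F4 as a mixture of carbinol epimers. Oxidation with Dess–Martin periodinane buffered with NaHCO3 in CH2Cl2 removes the new carbinol centre and should give 19.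

Step 13. Discrimination between aryl and alkyl acetates may be incomplete, through partial solvolysis of the C2 acetate or unfinished cleavage of the second aryl acetate. The fallback sets out from 24 and returns at 26, bypassing 25; it separates the two kinds of hydroxyl by protection. Benzylation of the phenols only (BnBr, K2CO3, acetone, reflux) should give (R)-1-[3,5-bis(benzyloxy)phenyl]-2-hydroxytridecan-8-one F5. Acetylation of the remaining secondary alcohol (Ac2O, pyridine, DMAP) should give (R)-1-[3,5-bis(benzyloxy)phenyl]-8-oxotridecan-2-yl acetate F6. Hydrogenolysis (H2, 1 atm, palladium on carbon, EtOAc, rt) then frees both phenols to give 26, leaving the dialkyl ketone and the homobenzylic acetate intact.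

Further compounds
F1 | step 10 | methyl (R)-9-[(tert-butyldimethylsilyl)oxy]-3,5,7-trioxo-14-(2-pentyl-1,3-dioxolan-2-yl)tetradecanoate | CCCCCC1(OCCO1)CCCCC[C@H](CC(=O)CC(=O)CC(=O)CC(=O)OC)O[Si](C)(C)C(C)(C)C
F2 | step 10 | methyl (R)-2-{2-[(tert-butyldimethylsilyl)oxy]-7-(2-pentyl-1,3-dioxolan-2-yl)heptyl}-4,6-dihydroxybenzoate | CCCCCC1(OCCO1)CCCCC[C@H](Cc2cc(O)cc(O)c2C(=O)OC)O[Si](C)(C)C(C)(C)C
F3 | step 9 | (R)-3-[(tert-butyldimethylsilyl)oxy]-8-(2-pentyl-1,3-dioxolan-2-yl)octanal | CCCCCC1(OCCO1)CCCCC[C@H](CC=O)O[Si](C)(C)C(C)(C)C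
F4 | step 9 | 6-{(6R)-6-[(tert-butyldimethylsilyl)oxy]-4-hydroxy-2-oxo-11-(2-pentyl-1,3-dioxolan-2-yl)undecyl}-2,2-dimethyl-4H-1,3-dioxin-4-one (epimers at the new carbinol) | CCCCCC1(OCCO1)CCCCC[C@H](CC(O)CC(=O)CC2=CC(=O)OC(C)(C)O2)O[Si](C)(C)C(C)(C)C
F5 | step 13 | (R)-1-[3,5-bis(benzyloxy)phenyl]-2-hydroxytridecan-8-one | CCCCCC(=O)CCCCC[C@H](Cc1cc(OCc2ccccc2)cc(OCc2ccccc2)c1)O
F6 | step 13 | (R)-1-[3,5-bis(benzyloxy)phenyl]-8-oxotridecan-2-yl acetate | CCCCCC(=O)CCCCC[C@H](Cc1cc(OCc2ccccc2)cc(OCc2ccccc2)c1)OC(C)=O
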